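**Retrosynthetic overview**
1. Last step: the pendant lactone (O–C18 bond), the pyrrole and the azepine are made together from furan amine 30 by singlet-oxygen dearomatization of the furan, reduction to the cis-enedione, double condensation with the tethered NH2, and capture of the resulting azafulvenium ion at C18 by the side-chain ester.
2. Enabling feature: C18 is bonded directly to the pyrrole α-carbon C3, and N4 sits between C3 and C9a, so the pyrrole is a disguised 1,4-dicarbonyl; a furan in its place holds one oxidation level more, which can only end on an α-side-chain carbon, and only C18 has a carboxyl oxygen five atoms away.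
3. Fused lactone: C12–C13 by alkylation of the furan-fused cyclohexanone 21 with (S)-lactate triflate (inversion), C11–O by equatorial hydride delivery and lactonization.
4. Furan (temporary ring): Sonogashira coupling of iodoenone 16 with alkyne 9, conjugate reduction, 5-endo-dig cycloisomerization; C10 and C9 come from catalytic asymmetric ethyl addition to quinone monoketal 10 and trans alkylation.
5. Ring order: cyclohexane (from the dienone) → furan → fused γ-lactone → azepine + pyrrole + pendant γ-lactone.

Key step: step 17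

Remark: locants are those of the target (N4; C5–C8 azepine CH2; C9; C9a, C1, C2, C3 pyrrole carbons; C10 ethyl-bearing; C11 oxygen-bearing; C12; C13 methyl-bearing; C18 oxygen-bearing carbon on C3; C20 methyl-bearing carbon of the pendant lactone) and are kept for the corresponding atoms of all intermediates.
Assumption: the (S,R,R)-phosphoramidite is taken to give (R)-12, by analogy with its sense of induction on cyclohex-2-enone; if the sense is opposite, the enantiomeric ligand is used.

**Route**

Step 1
Reactants: 1 hex-5-ynoic acid; 2 (S)-4-benzyloxazolidin-2-one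
Product: 4 (S)-4-benzyl-3-(hex-5-ynoyl)oxazolidin-2-one, via mixed pivalic anhydride 3 (not isolated)
Conditions: t-BuCOCl, Et3N, THF, −20 °C; then LiCl, 2, 23 °C
Reagents that add atoms: none
Why: N-acylation through the mixed anhydride needs no strong base, so the terminal alkyne is not deprotonated, and no stereocentre is formed.

Step 2
Reactants: 4 (S)-4-benzyl-3-(hex-5-ynoyl)oxazolidin-2-one
Product: 6 (S)-4-benzyl-3-[(S)-2-methylhex-5-ynoyl]oxazolidin-2-one, via sodium enolate 5 (not isolated)
Conditions: NaN(SiMe3)2, THF, −78 °C; then MeI, −78 °C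
Reagents that add atoms: iodomethane CI
Why: Evans alkylation, in which the chelated (Z)-enolate is methylated on the face away from the benzyl group, which sets the (S) centre that becomes C20.

Step 3
Reactants: 6 (S)-4-benzyl-3-[(S)-2-methylhex-5-ynoyl]oxazolidin-2-one
Product: 8 (S)-2-methylhex-5-ynoic acid, via peroxy acid 7 (not isolated)
Conditions: LiOH, H2O2, THF/H2O, 0 °C; then Na2SO3 (aq); then 1 M HCl
Reagents that add atoms: hydrogen peroxide OO
Why: Hydroperoxide attacks the exocyclic imide carbonyl selectively and the weakly basic medium should not epimerize the α-centre.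

Step 4
Reactants: 8 (S)-2-methylhex-5-ynoic acid
Product: 9 tert-butyl (S)-2-methylhex-5-ynoate
Conditions: tert-butyl 2,2,2-trichloroacetimidate, BF3·OEt2 (cat.), CH2Cl2/cyclohexane, 23 °C
Reagents that add atoms: tert-butyl 2,2,2-trichloroacetimidate CC(C)(C)OC(=N)C(Cl)(Cl)Cl
Why: Acid-catalysed tert-butylation by the imidate esterifies the acid under conditions that leave the α-centre and the alkyne untouched.

Step 5
Reactants: 10 4,4-dimethoxycyclohexa-2,5-dien-1-one
Product: 12 (R)-5-ethyl-4,4-dimethoxycyclohex-2-en-1-one, via ethylzinc enolate 11 (not isolated)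
Conditions: Et2Zn (1.2 equiv), Cu(OTf)2 (2 mol %), (S,R,R)-phosphoramidite [O,O'-(S)-1,1'-binaphthalene-2,2'-diyl N,N-bis((R)-1-phenylethyl)phosphoramidite] (4 mol %), toluene, −25 °C; then H2O
Reagents that add atoms: diethylzinc CC[Zn]CC
Why: Copper-catalysed asymmetric conjugate addition desymmetrizes the prochiral dienone, the ligand choosing the enantiotopic alkene face and so setting C10, while the second enone survives for the furan construction.

Step 6
Reactants: 12 (R)-5-ethyl-4,4-dimethoxycyclohex-2-en-1-one; 13 1-chloro-4-iodobutane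
Product: 15 (5R,6R)-6-(4-chlorobutyl)-5-ethyl-4,4-dimethoxycyclohex-2-en-1-one, via lithium dienolate 14 (not isolated)
Conditions: LiN(i-Pr)2, THF, −78 °C; then 13, DMPU, −78 → −20 °C
Reagents that add atoms: none
Why: Only C6–H can be removed (C4 is quaternary), and the cross-conjugated enolate should be alkylated at the iodide end anti to the neighbouring ethyl group, giving the trans arrangement (C9), which is also the thermodynamic one.

Step 7
Reactants: 15 (5R,6R)-6-(4-chlorobutyl)-5-ethyl-4,4-dimethoxycyclohex-2-en-1-one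
Product: 16 (5R,6R)-6-(4-chlorobutyl)-5-ethyl-2-iodo-4,4-dimethoxycyclohex-2-en-1-one
Conditions: I2, pyridine, CH2Cl2, 0 → 23 °C
Reagents that add atoms: iodine II
Why: α-Iodination of the enone by pyridine addition, iodination of the enolate and elimination, a sequence that tolerates 4,4-disubstituted cyclohexenones and touches no stereocentre.

Step 8
Reactants: 16 (5R,6R)-6-(4-chlorobutyl)-5-ethyl-2-iodo-4,4-dimethoxycyclohex-2-en-1-one; 9 tert-butyl (S)-2-methylhex-5-ynoate
Product: 17 tert-butyl (S)-6-[(4R,5R)-5-(4-chlorobutyl)-4-ethyl-3,3-dimethoxy-6-oxocyclohex-1-en-1-yl]-2-methylhex-5-ynoate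
Conditions: PdCl2(PPh3)2 (3 mol %), CuI (6 mol %), i-Pr2NH, THF, 23 °C
Reagents that add atoms: none
Why: Sonogashira coupling of an α-iodoenone, a reactive vinyl iodide, joins the two fragments under mild amine base that leaves the alkyl chloride and both stereocentres alone.

Step 9
Reactants: 17 tert-butyl (S)-6-[(4R,5R)-5-(4-chlorobutyl)-4-ethyl-3,3-dimethoxy-6-oxocyclohex-1-en-1-yl]-2-methylhex-5-ynoate
Product: 19 tert-butyl (2S)-6-[(4R,5R)-5-(4-chlorobutyl)-4-ethyl-3,3-dimethoxy-6-oxocyclohexyl]-2-methylhex-5-ynoate (both epimers at the alkynyl-bearing carbon), via lithium enolate 18 (not isolated)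
Conditions: LiBH(s-Bu)3, THF, −78 °C; then AcOH
Reagents that add atoms: none
Why: The bulky hydride should add 1,4 to the β-unsubstituted enone, and the configuration of the new α-carbon (or any allenyl ketone tautomer) is irrelevant because it converges in the next step.

Step 10
Reactants: 19 tert-butyl (2S)-6-[(4R,5R)-5-(4-chlorobutyl)-4-ethyl-3,3-dimethoxy-6-oxocyclohexyl]-2-methylhex-5-ynoate
Product: 20 tert-butyl (S)-4-[(6R,7R)-7-(4-chlorobutyl)-6-ethyl-5,5-dimethoxy-4,5,6,7-tetrahydro-1-benzofuran-2-yl]-2-methylbutanoate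
Conditions: AuCl3 (2 mol %), MeCN, 23 °C
Reagents that add atoms: none
Why: Gold-catalysed 5-endo-dig cycloisomerization of a β,γ-alkynyl ketone, in which the enol oxygen attacks the activated alkyne, gives the 2,3,5-trisubstituted furan, after which C9 is no longer epimerizable.

Step 11
Reactants: 20 tert-butyl (S)-4-[(6R,7R)-7-(4-chlorobutyl)-6-ethyl-5,5-dimethoxy-4,5,6,7-tetrahydro-1-benzofuran-2-yl]-2-methylbutanoate
Product: 21 tert-butyl (S)-4-[(6R,7R)-7-(4-chlorobutyl)-6-ethyl-5-oxo-4,5,6,7-tetrahydro-1-benzofuran-2-yl]-2-methylbutanoate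
Conditions: 1 M HCl, THF, 0 °C (argon)
Reagents that add atoms: water O
Why: Dilute acid hydrolyses the dimethyl ketal at a temperature at which the trialkylfuran and the tert-butyl ester survive, and C10 stays trans to the fixed C9 substituent, the more stable arrangement.

Step 12
Reactants: 22 methyl (S)-lactate
Product: 23 methyl (S)-2-(trifluoromethanesulfonyloxy)propanoate
Conditions: Tf2O, 2,6-lutidine, CH2Cl2, −78 → 0 °C
Reagents that add atoms: trifluoromethanesulfonic anhydride O=S(=O)(OS(=O)(=O)C(F)(F)F)C(F)(F)F
Why: O-Sulfonylation with a hindered base leaves the stereocentre untouched and gives an electrophile that reacts by clean SN2 inversion.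

Step 13
Reactants: 21 tert-butyl (S)-4-[(6R,7R)-7-(4-chlorobutyl)-6-ethyl-5-oxo-4,5,6,7-tetrahydro-1-benzofuran-2-yl]-2-methylbutanoate; 23 methyl (S)-2-(trifluoromethanesulfonyloxy)propanoate
Product: 25 methyl (S)-2-[(4S,6R,7R)-2-[(S)-4-tert-butoxy-3-methyl-4-oxobutyl]-7-(4-chlorobutyl)-6-ethyl-5-oxo-4,5,6,7-tetrahydro-1-benzofuran-4-yl]propanoate, via lithium enolate 24 (not isolated)
Conditions: LiN(SiMe3)2, THF, −78 °C; then 23, −78 → −30 °C; then DBU (0.1 equiv), 0 °C
Reagents that add atoms: none
Why: The ketone is deprotonated at C12 (furfurylic and α to C=O), SN2 alkylation by the triflate with inversion sets C13 as (S), and C12, which stays epimerizable, should settle with the new branch equatorial, cis to the C10 ethyl group.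

Step 14
Reactants: 25 methyl (S)-2-[(4S,6R,7R)-2-[(S)-4-tert-butoxy-3-methyl-4-oxobutyl]-7-(4-chlorobutyl)-6-ethyl-5-oxo-4,5,6,7-tetrahydro-1-benzofuran-4-yl]propanoate
Product: 27 furan-fused chloro lactone (9R,10R,11R,12S,13S), via hydroxy diester 26 (not isolated)
Conditions: LiBH(s-Bu)3, THF, −78 °C; then AcOH; then PPTS (cat.), CH2Cl2, 23 °C
Reagents that add atoms: none
Why: The bulky hydride should attack the ketone, flanked by two equatorial α-substituents, from the equatorial direction to give the axial C11 alcohol cis to both neighbours, which closes the cis-fused γ-lactone on the methyl ester by acyl substitution without touching C13.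

Step 15
Reactants: 27 furan-fused chloro lactone
Product: 28 furan-fused azido lactone
Conditions: NaN3, NaI (cat.), DMF, 60 °C
Reagents that add atoms: sodium azide [Na+].[N-]=[N+]=[N-]
Why: Iodide-assisted SN2 displacement at the primary chloride by the weakly basic azide should leave the lactone α-centre unchanged.

Step 16
Reactants: 28 furan-fused azido lactone
Product: 30 furan-fused amino lactone, via iminophosphorane 29 (not isolated)
Conditions: PPh3, THF, 23 °C; then H2O, 50 °C (product used at once)
Reagents that add atoms: none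
Why: Staudinger reduction converts the azide into the primary amine under neutral conditions that spare the furan, both esters and the lactone.

Step 17
Reactants: 30 furan-fused amino lactone
Product: 34 bisdehydroneotuberostemonine, via furan endoperoxide 31 (not isolated), via cis-enedione 32 (not isolated), via azafulvenium ion 33 (not isolated)
Conditions: O2, tetraphenylporphyrin (cat.), visible light, AcOH (20 equiv), CH2Cl2 (0.005 M), −78 °C; then Me2S, −78 → 23 °C; then TFA, 0 → 23 °C
Reagents that add atoms: none
Why: Proposed new method: Singlet oxygen adds across the furan (visible-light [4+2]) to the strained bicyclic endoperoxide 31, whose O–O bond is reduced by Me2S so that the ring falls open to cis-enedione 32; the tethered amine (protected as its acetate salt during the oxygenation) then condenses with the C9a ketone (7-exo-trig, azepine) and the nitrogen adds to the C3 ketone (5-exo-trig, pyrrole closed at N), and because 32 holds one oxidation level more than a Paal–Knorr diketone the two dehydrations cannot end at a neutral pyrrole but at azafulvenium ion 33, whose exocyclic carbon C18 is attacked by the carbonyl oxygen of the tert-butyl ester (5-exo-trig, pendant lactone) with loss of isobutene. The closest known reactions are the one-pot furan photooxygenation, reduction and amine condensations that give pyrrolones, the Paal–Knorr pyrrole synthesis, and the capture of azafulvenium ions from pyrrol-2-yl carbinols by oxygen nucleophiles; what is new is their merger at the pyrrole oxidation level, so that the extra oxidation level of the furan is relayed to a side-chain carbon. The only new stereocentre, C18, is controlled by the C20 methyl group: closure through an envelope with methyl and pyrrolyl both pseudo-equatorial should give the cis-lactone, and since the C18–O bond ionizes reversibly in TFA the same, more stable cis isomer is also the product of equilibration. The selectivity needed is positional, C18 against C9 (and through it C12) as the carbon that keeps the oxidation level: only the C18 cation has a nucleophile within reach of a five-membered ring and its capture is made irreversible by loss of isobutene, whereas the C9 cation and the vinylpyrrole tautomers can only return through proton transfers that TFA keeps fast. C9 may pass through an sp2 stage on this manifold but should settle in the configuration it enters with, trans to the C10 ethyl group with both substituents equatorial.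

**Compound list**
1 | hex-5-ynoic acid | C#CCCCC(=O)O | starting material
2 | (S)-4-benzyloxazolidin-2-one | O=C1N[C@@H](Cc2ccccc2)CO1 | starting material
3 | hex-5-ynoic pivalic anhydride | C#CCCCC(=O)OC(=O)C(C)(C)C | intermediate
4 | (S)-4-benzyl-3-(hex-5-ynoyl)oxazolidin-2-one | C#CCCCC(=O)N1[C@@H](Cc2ccccc2)COC1=O | intermediate
5 | sodium (Z)-enolate of 4 | C#CCC/C=C(\[O-])N1[C@@H](Cc2ccccc2)COC1=O.[Na+] | intermediate
6 | (S)-4-benzyl-3-[(S)-2-methylhex-5-ynoyl]oxazolidin-2-one | C#CCC[C@H](C)C(=O)N1[C@@H](Cc2ccccc2)COC1=O | intermediate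
7 | (S)-2-methylhex-5-yneperoxoic acid (lithium salt in the flask) | C#CCC[C@H](C)C(=O)OO | intermediate
8 | (S)-2-methylhex-5-ynoic acid | C#CCC[C@H](C)C(=O)O | intermediate
9 | tert-butyl (S)-2-methylhex-5-ynoate | C#CCC[C@H](C)C(=O)OC(C)(C)C | intermediate
10 | 4,4-dimethoxycyclohexa-2,5-dien-1-one | COC1(OC)C=CC(=O)C=C1 | starting material
11 | ethylzinc enolate of 12 | CC[C@@H]1C=C(O[Zn]CC)C=CC1(OC)OC | intermediate
12 | (R)-5-ethyl-4,4-dimethoxycyclohex-2-en-1-one | CC[C@H]1C(OC)(OC)C=CC(=O)C1 | intermediate
13 | 1-chloro-4-iodobutane | ClCCCCI | starting material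
14 | lithium dienolate of 12 (deprotonated at C6) | CC[C@@H]1C=C([O-])C=CC1(OC)OC.[Li+] | intermediate
15 | (5R,6R)-6-(4-chlorobutyl)-5-ethyl-4,4-dimethoxycyclohex-2-en-1-one (trans) | CC[C@H]1C(OC)(OC)C=CC(=O)[C@@H]1CCCCCl | intermediate
16 | (5R,6R)-6-(4-chlorobutyl)-5-ethyl-2-iodo-4,4-dimethoxycyclohex-2-en-1-one | CC[C@H]1C(OC)(OC)C=C(I)C(=O)[C@@H]1CCCCCl | intermediate
17 | tert-butyl (S)-6-[(4R,5R)-5-(4-chlorobutyl)-4-ethyl-3,3-dimethoxy-6-oxocyclohex-1-en-1-yl]-2-methylhex-5-ynoate | CC[C@H]1C(OC)(OC)C=C(C#CCC[C@H](C)C(=O)OC(C)(C)C)C(=O)[C@@H]1CCCCCl | intermediate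
18 | lithium enolate of 19 | CC[C@H]1C(OC)(OC)CC(C#CCC[C@H](C)C(=O)OC(C)(C)C)=C([O-])[C@@H]1CCCCCl.[Li+] | intermediate
19 | tert-butyl (2S)-6-[(4R,5R)-5-(4-chlorobutyl)-4-ethyl-3,3-dimethoxy-6-oxocyclohexyl]-2-methylhex-5-ynoate, both epimers at the alkynyl-bearing ring carbon | CC[C@H]1C(OC)(OC)CC(C#CCC[C@H](C)C(=O)OC(C)(C)C)C(=O)[C@@H]1CCCCCl | intermediate
20 | tert-butyl (S)-4-[(6R,7R)-7-(4-chlorobutyl)-6-ethyl-5,5-dimethoxy-4,5,6,7-tetrahydro-1-benzofuran-2-yl]-2-methylbutanoate | CC[C@H]1C(OC)(OC)Cc2cc(CC[C@H](C)C(=O)OC(C)(C)C)oc2[C@@H]1CCCCCl | intermediate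
21 | tert-butyl (S)-4-[(6R,7R)-7-(4-chlorobutyl)-6-ethyl-5-oxo-4,5,6,7-tetrahydro-1-benzofuran-2-yl]-2-methylbutanoate | CC[C@H]1C(=O)Cc2cc(CC[C@H](C)C(=O)OC(C)(C)C)oc2[C@@H]1CCCCCl | intermediate
22 | methyl (S)-lactate | C[C@H](O)C(=O)OC | starting material
23 | methyl (S)-2-(trifluoromethanesulfonyloxy)propanoate | C[C@H](OS(=O)(=O)C(F)(F)F)C(=O)OC | intermediate
24 | lithium enolate of 21 (C11–O, C11=C12) | CC[C@H]1C([O-])=Cc2cc(CC[C@H](C)C(=O)OC(C)(C)C)oc2[C@@H]1CCCCCl.[Li+] | intermediate
25 | methyl (S)-2-[(4S,6R,7R)-2-[(S)-4-tert-butoxy-3-methyl-4-oxobutyl]-7-(4-chlorobutyl)-6-ethyl-5-oxo-4,5,6,7-tetrahydro-1-benzofuran-4-yl]propanoate | CC[C@H]1C(=O)[C@@H]([C@H](C)C(=O)OC)c2cc(CC[C@H](C)C(=O)OC(C)(C)C)oc2[C@@H]1CCCCCl | intermediate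
26 | (4S,5R,6R,7R)-5-hydroxy analogue of 25 (axial OH, cis to the C10 ethyl and the C12 branch) | CC[C@H]1[C@@H](O)[C@@H]([C@H](C)C(=O)OC)c2cc(CC[C@H](C)C(=O)OC(C)(C)C)oc2[C@@H]1CCCCCl | intermediate
27 | chloro lactone: 4,5,6,7-tetrahydro-1-benzofuran with the (S)-CH2CH2CH(CH3)CO2t-Bu chain on the furan α-carbon, 4-chlorobutyl on C9, ethyl on C10 and a cis-fused γ-lactone across C11–C12 (ring O on C11, methyl-bearing C13 on C12); 9R,10R,11R,12S,13S; H10, H11, H12, H13 all cis, H9 trans to H10 | CC[C@H]1[C@H]2OC(=O)[C@@H](C)[C@H]2c2cc(CC[C@H](C)C(=O)OC(C)(C)C)oc2[C@@H]1CCCCCl | intermediate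
28 | azido lactone: 27 with N3 in place of Cl | CC[C@H]1[C@H]2OC(=O)[C@@H](C)[C@H]2c2cc(CC[C@H](C)C(=O)OC(C)(C)C)oc2[C@@H]1CCCCN=[N+]=[N-] | intermediate
29 | iminophosphorane: 27 with N=PPh3 in place of Cl | CC[C@H]1[C@H]2OC(=O)[C@@H](C)[C@H]2c2cc(CC[C@H](C)C(=O)OC(C)(C)C)oc2[C@@H]1CCCCN=P(c3ccccc3)(c3ccccc3)c3ccccc3 | intermediate
30 | amino lactone: 27 with NH2 in place of Cl | CC[C@H]1[C@H]2OC(=O)[C@@H](C)[C@H]2c2cc(CC[C@H](C)C(=O)OC(C)(C)C)oc2[C@@H]1CCCCN | intermediate
31 | furan endoperoxide of 30 (2,3,7-trioxabicyclo[2.2.1]hept-5-ene; either face; amine as acetate salt) | CC[C@H]1[C@H]2OC(=O)[C@@H](C)[C@H]2C2=CC3(CC[C@H](C)C(=O)OC(C)(C)C)OOC2(O3)[C@@H]1CCCCN | intermediate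
32 | (Z)-enedione: cyclohexanone (C9a=O) with exocyclic C1=C2H–C3(=O)–side chain, the two carbonyls cis (amine as acetate salt) | CC[C@H]1[C@H]2OC(=O)[C@@H](C)[C@H]2/C(=C/C(=O)CC[C@H](C)C(=O)OC(C)(C)C)C(=O)[C@@H]1CCCCN | intermediate
33 | azafulvenium ion (pyrrolo-azepine with exocyclic C3=C18 and N4=C9a iminium; tert-butyl ester) | CC[C@H]1[C@H]2OC(=O)[C@@H](C)[C@H]2C2=CC(=CC[C@H](C)C(=O)OC(C)(C)C)[N+]3=C2[C@@H]1CCCC3 | intermediate
34 | bisdehydroneotuberostemonine (9R,10R,11R,12S,13S,18S,20S) | CC[C@H]1[C@H]2OC(=O)[C@@H](C)[C@H]2c2cc([C@@H]3C[C@H](C)C(=O)O3)n3c2[C@@H]1CCCC3 | target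

**Step count**
Total: 17 steps. Longest linear sequence: 13 steps (1–4, 8–11, 13–17).

**Three steps most likely to fail**

1. Step 17 (proposed new method). What may go wrong: the oxidation level may leak from the azafulvenium manifold to C9 or, through it, to C12 (elimination to vinylpyrroles or to a conjugated butenolide). The azafulvenium may also alkylate the free pyrrole β-position of another molecule, and control at C18 by the remote C20 methyl group may be low. Fallback from 30, returning at 34: the oxidant is left out and the furan is recyclized by the tethered amine under acid alone (TFA, CH2Cl2, then AcOH, 60 °C). This is the known furan ring opening to the 1,4-diketone followed by Paal–Knorr closure, and the tert-butyl ester is cleaved in the same pot, giving the tetracyclic pyrrole acid F1. F1 is then treated with DDQ (CH2Cl2, 0 °C), which abstracts hydride from the methylene next to the pyrrole α-carbon; the carboxylate closes the lactone on the cation (a benzylic-type oxidative lactonization), which gives 34. This fallback does not remove the C9-against-C18 competition.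

2. Step 13. What may go wrong: O-alkylation of the enolate or elimination of the secondary triflate, and poor facial selectivity at C12 that the equilibration does not correct. Fallback from 21, returning at 27: enolate 24 is alkylated with methyl bromoacetate, which creates no centre at C13, to give keto diester F2. LiBH(s-Bu)3 reduction and lactonization as in step 14 give the nor-methyl lactone F3. LiN(i-Pr)2 followed by Me2N=CH2+ I− gives Mannich base F4, and MeI followed by NaHCO3 gives the α-methylene lactone F5. Hydrogenation with RhCl(PPh3)3 and H2 from the convex face of the cis-fused bicycle sets C13 and gives 27.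

3. Step 14. What may go wrong: enolization of the hindered, benzylic-type ketone by the basic hydride in place of reduction, or insufficient facial selectivity. Fallback from 25, returning at 27: NaBH4 in MeOH at −20 °C (axial attack, too weakly basic to enolize) gives the equatorial C11 alcohol F6. LiOH in THF/H2O cleaves only the methyl ester to give hydroxy acid F7. Mitsunobu lactonization (PPh3, DIAD) then closes the lactone with inversion at C11 and gives 27.

**Further compounds**
F1 | step 17 | tetracyclic pyrrole acid (target skeleton with the open (S)-CH2CH2CH(CH3)CO2H chain on C3) | CC[C@H]1[C@H]2OC(=O)[C@@H](C)[C@H]2c2cc(CC[C@H](C)C(=O)O)n3c2[C@@H]1CCCC3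
F2 | step 13 | keto diester with CH2CO2CH3 on C12 (analogue of 25 without the C13 methyl) | CC[C@H]1C(=O)[C@@H](CC(=O)OC)c2cc(CC[C@H](C)C(=O)OC(C)(C)C)oc2[C@@H]1CCCCCl
F3 | step 13 | nor-methyl chloro lactone (27 without the C13 methyl) | CC[C@H]1[C@H]2OC(=O)C[C@H]2c2cc(CC[C@H](C)C(=O)OC(C)(C)C)oc2[C@@H]1CCCCCl
F4 | step 13 | Mannich base (F3 with CH2N(CH3)2 on C13, configuration there immaterial) | CC[C@H]1[C@H]2OC(=O)C(CN(C)C)[C@H]2c2cc(CC[C@H](C)C(=O)OC(C)(C)C)oc2[C@@H]1CCCCCl
F5 | step 13 | α-methylene lactone (C13=CH2) | CC[C@H]1[C@H]2OC(=O)C(=C)[C@H]2c2cc(CC[C@H](C)C(=O)OC(C)(C)C)oc2[C@@H]1CCCCCl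
F6 | step 14 | C11 epimer of 26 (equatorial OH, trans to both neighbours) | CC[C@H]1[C@H](O)[C@@H]([C@H](C)C(=O)OC)c2cc(CC[C@H](C)C(=O)OC(C)(C)C)oc2[C@@H]1CCCCCl
F7 | step 14 | hydroxy acid from F6 (methyl ester cleaved, tert-butyl ester kept) | CC[C@H]1[C@H](O)[C@@H]([C@H](C)C(=O)O)c2cc(CC[C@H](C)C(=O)OC(C)(C)C)oc2[C@@H]1CCCCCl
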